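**Strategy** (numbering: C1 lactone carbonyl, C2 CH2, C3 CHOH, C4 ring carbon carrying CH3 and the ring oxygen, C5 exocyclic CH2, C6 chain carbinol, C7–C22 alkyl chain)
- Enabling feature: C5 is a methylene locked between two fully substituted methyl carbinols, C4 of the γ-lactone ring and C6 of the chain. Displacement at this doubly neopentyl carbon is not feasible, but C5–C6–O is the skeleton of a terminal epoxide, and C4 is a latent methyl ketone whose neighbour C3 carries an oxygen that can direct an addition.
- Cuts: the lactone C1–O(C4) bond (C1 taken back to a primary alcohol), then C4–C5 (C5 carbanion from a reductively opened epoxide plus a C4 ketone), then C7–C8 (alkyl Grignard plus the epoxide CH2 of a glycidol).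
- Forward order: C7–C8 is joined first, the two halves are united at C4–C5, and the only ring, the γ-lactone, closes last by oxidation of the C1/C4 diol.
- Stereochemistry: C6 comes from (S)-2-methylglycidol (its C–O bond is never broken), C3 from (S)-α-hydroxy-γ-butyrolactone, and C4 is set by 1,2-induction from C3 through a magnesium chelate in the key step.

Key step: step 6

Remark on the chemistry: lithium 4,4'-di-tert-butylbiphenylide (LiDBB) is taken as a titrated stock solution in THF, prepared beforehand from lithium and the arene.

**Step 1**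
Reactants: 1 1-bromopentadecane; 2 (S)-2-methylglycidol [(S)-(2-methyloxiran-2-yl)methanol]
Product: 4 (R)-2-methyloctadecane-1,2-diol, via pentadecylmagnesium bromide 3 (not isolated)
Conditions: 1 (2.4 equiv), Mg, THF, 40 °C; then CuI (10 mol%), 2 (1.0 equiv), −30 → 0 °C; aq. NH4Cl
Reagents that add atoms: none
Why: Copper-catalysed Grignard opening of an epoxide (SN2 at the unsubstituted ring CH2, after the first equivalent of 3 has turned the hydroxyl into its magnesium alkoxide) joins C7 to C8 without touching the quaternary carbon, so C6 keeps the configuration of 2; a Payne shift of the alkoxide is harmless because it regenerates the same enantiomer of 2.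

**Step 2**
Reactants: 4 (R)-2-methyloctadecane-1,2-diol
Product: 6 (R)-2-hexadecyl-2-methyloxirane, via primary tosylate 5 (not isolated)
Conditions: NaH (2.5 equiv), THF, 0 °C → rt; N-tosylimidazole (1.05 equiv), 0 °C → rt
Reagents that add atoms: none
Why: One-flask conversion of a 1,2-diol into an epoxide (selective sulfonylation of the primary alkoxide, then 3-exo-tet Williamson closure by the tertiary alkoxide); the C6–O bond is kept, so the configuration is retained.

**Step 3**
Reactants: 7 (S)-α-hydroxy-γ-butyrolactone [(3S)-3-hydroxyoxolan-2-one]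
Product: 8 (S)-2,4-dihydroxy-N-methoxy-N-methylbutanamide
Conditions: MeNH(OMe)·HCl (3 equiv), AlMe3 (3 equiv), CH2Cl2, 0 °C → rt; aq. Rochelle salt; crude product taken on
Reagents that add atoms: N,O-dimethylhydroxylamine hydrochloride, CNOC.Cl
Why: Weinreb aminolysis of a lactone by the aluminium amide formed from AlMe3 and the amine salt; acyl–oxygen cleavage frees the primary C1 hydroxyl and leaves the C3 stereocentre untouched.

**Step 4**
Reactants: 8 (S)-2,4-dihydroxy-N-methoxy-N-methylbutanamide
Product: 9 (S)-N-methoxy-N,2,2-trimethyl-1,3-dioxane-4-carboxamide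
Conditions: 2-methoxypropene (1.5 equiv), PPTS (5 mol%), CH2Cl2, 0 °C → rt; Et3N quench
Reagents that add atoms: 2-methoxypropene, COC(C)=C
Why: Acid-catalysed ketalization of a 1,3-diol with an enol ether (mixed ketal at the primary hydroxyl, then closure to the 1,3-dioxane), which under these nearly neutral, kinetic conditions should outrun the return of the γ-hydroxy amide to lactone 7.

**Step 5**
Reactants: 9 (S)-N-methoxy-N,2,2-trimethyl-1,3-dioxane-4-carboxamide; 10 methylmagnesium bromide
Product: 11 (S)-1-(2,2-dimethyl-1,3-dioxan-4-yl)ethan-1-one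
Conditions: 10 (1.5 equiv), THF, −20 → 0 °C; aq. NH4Cl
Reagents that add atoms: methylmagnesium bromide (compound 10), C[Mg]Br
Why: Weinreb ketone synthesis: the magnesium chelate of the tetrahedral adduct holds until work-up, so only one methyl group adds and the α-alkoxy centre C3 is not epimerized.

**Step 6**
Reactants: 6 (R)-2-hexadecyl-2-methyloxirane; 11 (S)-1-(2,2-dimethyl-1,3-dioxan-4-yl)ethan-1-one
Product: 14 (2S,4R)-2-[(4S)-2,2-dimethyl-1,3-dioxan-4-yl]-4-methylicosane-2,4-diol, via beta-oxido organolithium 12 (not isolated), via beta-oxido organomagnesium 13 (not isolated)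
Conditions: 6 (1.3 equiv), LiDBB (2.6 equiv), THF, −78 °C; MgBr2·OEt2 (2.8 equiv), −78 °C; 11 (1.0 equiv) in Et2O, −78 → −40 °C; aq. NH4Cl
Reagents that add atoms: none
Why: Two single-electron transfers from the arene radical anion cleave the less substituted C5–O bond of 6 and leave a primary C5 carbanion beside the tertiary C6 lithium alkoxide (oxide is too poor a leaving group for β-elimination at −78 °C); lithium–magnesium exchange then gives a less basic carbanion that adds 1,2 to the C4 carbonyl of 11 and forms the C4–C5 bond. The closest known reaction type is the reductive lithiation of epoxides to β-lithioalkoxides followed by carbonyl addition to give 1,3-diols, combined with the Cram-chelate addition of Grignard reagents to α-alkoxy ketones. No ring closes in this step. The new stereocentre C4 is controlled by C3: magnesium is held between the carbonyl oxygen and the dioxane oxygen on C3 in a five-membered chelate, and the carbanion enters from the face that carries the C3 hydrogen, anti to C2, which should give the 4S carbinol with O3 and C5 cis in the later lactone. The step needs facial selectivity at C4 and addition in preference to enolization of the methyl ketone; the chelate, the small primary nucleophile, the magnesium counter-ion and the low temperature should secure both. C3 and C6 are not affected because no bond to either is made or broken.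

**Step 7**
Reactants: 14 (2S,4R)-2-[(4S)-2,2-dimethyl-1,3-dioxan-4-yl]-4-methylicosane-2,4-diol
Product: 15 (3S,4S,6R)-4,6-dimethyldocosane-1,3,4,6-tetraol
Conditions: AcOH/THF/H2O (3:1:1), 40 °C
Reagents that add atoms: none
Why: Acid hydrolysis of the isopropylidene ketal through its oxocarbenium ion; aqueous acetic acid is too weak to ionize the two tertiary carbinols, and no bond to a stereocentre is broken.

**Step 8**
Reactants: 15 (3S,4S,6R)-4,6-dimethyldocosane-1,3,4,6-tetraol
Product: 18 (4S,5S)-4-hydroxy-5-[(2R)-2-hydroxy-2-methyloctadecyl]-5-methyloxolan-2-one (target CNP0079572.1), via hydroxy aldehyde 16 (not isolated), via lactol 17 (not isolated)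
Conditions: TEMPO (20 mol%), PhI(OAc)2 (2.5 equiv), CH2Cl2, rt
Reagents that add atoms: none
Why: TEMPO/PhI(OAc)2 oxidative lactonization of a 1,4-diol: the oxoammonium ion oxidizes the unhindered primary C1 carbinol much faster than the secondary C3 carbinol, the aldehyde is captured by the C4 hydroxyl (5-exo-trig) as the lactol, and a second oxidation gives the γ-lactone, the tertiary C6 hydroxyl being inert.

**Compound list**
1 | 1-bromopentadecane | CCCCCCCCCCCCCCCBr | starting material
2 | (S)-2-methylglycidol, (S)-(2-methyloxiran-2-yl)methanol | C[C@]1(CO)CO1 | starting material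
3 | pentadecylmagnesium bromide (formed in the flask) | CCCCCCCCCCCCCCC[Mg]Br | intermediate
4 | (R)-2-methyloctadecane-1,2-diol | CCCCCCCCCCCCCCCC[C@@](C)(O)CO | intermediate
5 | (R)-2-hydroxy-2-methyloctadecyl 4-methylbenzenesulfonate (formed in the flask as its sodium alkoxide) | CCCCCCCCCCCCCCCC[C@@](C)(O)COS(=O)(=O)c1ccc(C)cc1 | intermediate
6 | (R)-2-hexadecyl-2-methyloxirane | CCCCCCCCCCCCCCCC[C@@]1(C)OC1 | intermediate
7 | (S)-α-hydroxy-γ-butyrolactone, (3S)-3-hydroxyoxolan-2-one | O[C@H]1CCOC1=O | starting material
8 | (S)-2,4-dihydroxy-N-methoxy-N-methylbutanamide | CON(C)C(=O)[C@@H](O)CCO | intermediate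
9 | (S)-N-methoxy-N,2,2-trimethyl-1,3-dioxane-4-carboxamide | CON(C)C(=O)[C@@H]1CCOC(C)(C)O1 | intermediate
10 | methylmagnesium bromide | C[Mg]Br | starting material
11 | (S)-1-(2,2-dimethyl-1,3-dioxan-4-yl)ethan-1-one | CC(=O)[C@@H]1CCOC(C)(C)O1 | intermediate
12 | lithium 1-lithio-2-methyloctadecan-2-olate, C5-lithio C6-lithium alkoxide with the configuration of 6 at C6 (formed in the flask) | CCCCCCCCCCCCCCCC[C@@](C)(O[Li])C[Li] | intermediate
13 | bromomagnesium 1-(bromomagnesio)-2-methyloctadecan-2-olate, the magnesium counterpart of 12 (formed in the flask) | CCCCCCCCCCCCCCCC[C@@](C)(O[Mg]Br)C[Mg]Br | intermediate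
14 | (2S,4R)-2-[(4S)-2,2-dimethyl-1,3-dioxan-4-yl]-4-methylicosane-2,4-diol | CCCCCCCCCCCCCCCC[C@@](C)(O)C[C@](C)(O)[C@@H]1CCOC(C)(C)O1 | intermediate
15 | (3S,4S,6R)-4,6-dimethyldocosane-1,3,4,6-tetraol | CCCCCCCCCCCCCCCC[C@@](C)(O)C[C@](C)(O)[C@@H](O)CCO | intermediate
16 | (3S,4S,6R)-3,4,6-trihydroxy-4,6-dimethyldocosanal (formed in the flask) | CCCCCCCCCCCCCCCC[C@@](C)(O)C[C@](C)(O)[C@@H](O)CC=O | intermediate
17 | (4S,5S)-5-[(2R)-2-hydroxy-2-methyloctadecyl]-5-methyloxolane-2,4-diol, both anomers (formed in the flask) | CCCCCCCCCCCCCCCC[C@@](C)(O)C[C@]1(C)OC(O)C[C@@H]1O | intermediate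
18 | (4S,5S)-4-hydroxy-5-[(2R)-2-hydroxy-2-methyloctadecyl]-5-methyloxolan-2-one, CNP0079572.1 | CCCCCCCCCCCCCCCC[C@@](C)(O)C[C@]1(C)OC(=O)C[C@@H]1O | target

**Step count and risks**
Total steps: 8. Longest linear sequence: 6 steps (steps 3 to 8, from lactone 7); the other branch is steps 1 and 2.

The three steps most likely to fail:

1. Step 6. The carbanion may remove a proton from the methyl ketone instead of adding, and the acetonide oxygen may chelate too weakly, so that attack through the open Felkin–Anh arrangement erodes or reverses the facial selectivity at C4. The fallback introduces the two carbon groups on C4 in the reverse order on a substrate that cannot chelate. It sets out from diol amide 8 (and epoxide 6). Both hydroxyls are silylated under basic conditions (TBSCl, imidazole, DMF) to give (S)-2,4-bis(tert-butyldimethylsilyloxy)-N-methoxy-N-methylbutanamide F1. Organolithium 12, made from 6 as in step 6 but without magnesium, should acylate F1 at −78 °C, where no enolizable ketone meets the carbanion, to give the β-hydroxy ketone (3S,6R)-1,3-bis(tert-butyldimethylsilyloxy)-6-hydroxy-6-methyldocosan-4-one F2. Methylmagnesium bromide 10 (3 equiv, THF, −78 °C, where the magnesium aldolate should not fragment) then adds to the C4 ketone in the Felkin–Anh sense, anti to the C3 silyloxy group. With methyl as the incoming group this leads to the same 4S carbinol, (3S,4S,6R)-1,3-bis(tert-butyldimethylsilyloxy)-4,6-dimethyldocosane-4,6-diol F3. TBAF in THF removes both silyl groups, and the route is rejoined at tetraol 15.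

2. Step 8. The oxoammonium ion may also oxidize the C3 carbinol, and the β-hydroxy aldehyde or the β-hydroxy lactone may lose water across C2–C3. The fallback carries out the oxidation with O3 and O4 masked and closes the ring by acid instead of by lactol oxidation. It sets out from 14. Acid equilibration (PPTS, acetone, rt) should move the isopropylidene group from the six-membered dioxane to the more stable five-membered dioxolane across O3/O4 and free the primary hydroxyl, giving 2-[(4S,5S)-5-[(2R)-2-hydroxy-2-methyloctadecyl]-2,2,5-trimethyl-1,3-dioxolan-4-yl]ethan-1-ol F4. TEMPO/PhI(OAc)2 in MeCN–water should take this primary alcohol to 2-[(4S,5S)-5-[(2R)-2-hydroxy-2-methyloctadecyl]-2,2,5-trimethyl-1,3-dioxolan-4-yl]acetic acid F5. Aqueous trifluoroacetic acid then removes the ketal, and the freed 4-hydroxy acid should close to the γ-lactone, which rejoins the route at target 18.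

3. Step 1. With the hydroxyl of 2 present as its magnesium alkoxide, alkyl transfer from copper may be slow, and bromide may open the epoxide instead (bromohydrin formation). The fallback turns the hydroxyl into the leaving group before the chain is attached. It sets out from 2. TsCl, Et3N and DMAP in CH2Cl2 give (R)-(2-methyloxiran-2-yl)methyl 4-methylbenzenesulfonate F6 (same spatial arrangement as 2; the descriptor changes only through the priority rules). Grignard reagent 3 (1.2 equiv) with catalytic Li2CuCl4 in THF at −40 °C should open the epoxide at its CH2 and give the alkoxide of hydroxy tosylate 5, which K2CO3 in methanol closes to epoxide 6. The route is rejoined there, and diol 4 is bypassed.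

**Further compounds**
F1 | step 6 | (S)-2,4-bis(tert-butyldimethylsilyloxy)-N-methoxy-N-methylbutanamide | CON(C)C(=O)[C@@H](O[Si](C)(C)C(C)(C)C)CCO[Si](C)(C)C(C)(C)C
F2 | step 6 | (3S,6R)-1,3-bis(tert-butyldimethylsilyloxy)-6-hydroxy-6-methyldocosan-4-one | CCCCCCCCCCCCCCCC[C@@](C)(O)CC(=O)[C@@H](O[Si](C)(C)C(C)(C)C)CCO[Si](C)(C)C(C)(C)C
F3 | step 6 | (3S,4S,6R)-1,3-bis(tert-butyldimethylsilyloxy)-4,6-dimethyldocosane-4,6-diol | CCCCCCCCCCCCCCCC[C@@](C)(O)C[C@](C)(O)[C@@H](O[Si](C)(C)C(C)(C)C)CCO[Si](C)(C)C(C)(C)C
F4 | step 8 | 2-[(4S,5S)-5-[(2R)-2-hydroxy-2-methyloctadecyl]-2,2,5-trimethyl-1,3-dioxolan-4-yl]ethan-1-ol | CCCCCCCCCCCCCCCC[C@@](C)(O)C[C@]1(C)OC(C)(C)O[C@H]1CCO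
F5 | step 8 | 2-[(4S,5S)-5-[(2R)-2-hydroxy-2-methyloctadecyl]-2,2,5-trimethyl-1,3-dioxolan-4-yl]acetic acid | CCCCCCCCCCCCCCCC[C@@](C)(O)C[C@]1(C)OC(C)(C)O[C@H]1CC(=O)O
F6 | step 1 | (R)-(2-methyloxiran-2-yl)methyl 4-methylbenzenesulfonate | C[C@]1(COS(=O)(=O)c2ccc(C)cc2)CO1
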